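Ring B is a cyclohexene whose bonds C6–C7 and C5–C10 (labdane locants; C5–C10 is the fusion bond shared by rings A and B) are the two sigma bonds of a [4+2] cycloaddition. An intramolecular Diels–Alder reaction of an acyclic (E)-2-ethoxy-1,3-diene (C7=C8–C9=C10) with an (E)-vinyl sulfone (C5=C6), joined by the four-carbon tether C1–C4 that carries the C3 silyloxy stereocentre and the C4 gem-dimethyl group, closes rings A and B at once and sets C5 and C10 from C3. The C8 enol ether and C6 sulfone then deliver the C9 side chain, the C7=C8 alkene and the C8 methyl group; the C32 acid is attached last.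

Key step: step 7

Remark: locants follow labdane numbering (ring A: C1–C5 and C10; ring B: C5–C10; side chain C11–C16 on C9; C17 on C8; C18 and C19 on C4; C20 on C10).
Remark: the acyl residue of the target is read as 32-hydroxydotriacontanoyl (one carboxyl carbon and 31 CH2 groups).

Step 1
Reactants: 1 pent-4-yn-1-ol
Product: 3 (4E)-5-iodo-4-methylpent-4-en-1-ol, via alkenylalane 2 (not isolated)
Conditions: Me3Al (3 equiv), Cp2ZrCl2 (0.25 equiv), CH2Cl2, 0 °C to rt; then I2, THF, −30 °C
Reagents that add atoms: trimethylaluminium, C[Al](C)C; iodine, II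
Why: Negishi zirconium-catalysed syn-carboalumination puts CH3 on the internal and aluminium on the terminal alkyne carbon, and iodinolysis with retention should give the (E)-iodoalkene that later fixes the C9=C10 geometry of the diene.

Step 2
Reactants: 3 (4E)-5-iodo-4-methylpent-4-en-1-ol
Product: 4 (4E)-5-iodo-4-methylpent-4-enal
Conditions: TEMPO (10 mol %), PhI(OAc)2, CH2Cl2, rt
Reagents that add atoms: none
Why: TEMPO/PhI(OAc)2 oxidation should stop at the aldehyde and leave the iodoalkene untouched.

Step 3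
Reactants: 4 (4E)-5-iodo-4-methylpent-4-enal
Product: 6 (4R,7E)-8-iodo-3,3,7-trimethylocta-1,7-dien-4-ol, via borinate 5 (not isolated)
Conditions: (−)-Ipc2BOMe, prenylmagnesium chloride, Et2O, −78 °C to 0 °C; then 4, −78 °C; then NaOH, H2O2
Reagents that add atoms: 3-methylbut-2-enylmagnesium chloride, CC(C)=CC[Mg]Cl
Why: Brown asymmetric reverse prenylation (allylboration through a chair transition state with attack by the dimethyl-substituted terminus) should build the C4 quaternary carbon with its vinyl group and set C3 as R under control of the isopinocampheyl groups derived from (+)-α-pinene.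

Step 4
Reactants: 6 (4R,7E)-8-iodo-3,3,7-trimethylocta-1,7-dien-4-ol
Product: 7 TBS ether of 6
Conditions: TBSOTf, 2,6-lutidine, CH2Cl2, −78 °C to 0 °C
Reagents that add atoms: tert-butyldimethylsilyl trifluoromethanesulfonate, CC(C)(C)[Si](C)(C)OS(=O)(=O)C(F)(F)F
Why: silylation with the silyl triflate should protect the hindered neopentyl-type secondary alcohol for all later steps.

Step 5
Reactants: 7 TBS ether of 6
Product: 9 (E)-vinyl sulfone, via iodo sulfone 8 (not isolated)
Conditions: PhSO2Na, I2, EtOAc/H2O, rt; then Et3N, MeCN, rt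
Reagents that add atoms: sodium benzenesulfinate, [Na+].[O-]S(=O)c1ccccc1
Why: radical iodosulfonylation of the terminal vinyl group (sulfonyl radical to CH2, iodine transfer to C5) followed by dehydroiodination should give the (E)-vinyl sulfone, while the trisubstituted iodoalkene is much less reactive toward the sulfonyl radical.

Step 6
Reactants: 9 (E)-vinyl sulfone
Product: 10 ethoxy triene
Conditions: tributyl(1-ethoxyvinyl)stannane, Pd(PPh3)4 (5 mol %), CuI (10 mol %), DMF, 40 °C
Reagents that add atoms: tributyl(1-ethoxyvinyl)stannane, CCOC(=C)[Sn](CCCC)(CCCC)CCCC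
Why: Stille coupling with retention of the iodoalkene geometry should give the (E)-2-ethoxy-1,3-diene with the tether trans to C8.

Step 7
Reactants: 10 ethoxy triene
Product: 11 trans-fused cycloadduct (enol ether sulfone)
Conditions: toluene (0.01 M), BHT, Et3N (0.1 equiv), sealed tube, 140 °C
Reagents that add atoms: none
Why: A concerted, asynchronous intramolecular [4+2] cycloaddition (type 1 intramolecular Diels–Alder reaction of a 1,7,9-decatriene) between the diene C7=C8–C9=C10 and the vinyl sulfone C5=C6 should form C6–C7 and C5–C10 together; the closest known reactions are thermal intramolecular Diels–Alder reactions of 1-sulfonyl- and 1-nitro-deca-1,7,9-trienes and cycloadditions of 2-alkoxydienes with a dialkylated terminus. Ring B closes as the six-membered ring of the cycloaddition, and ring A closes at the same moment as the six-membered ring made by the tether C1–C4, fused across C5–C10. The trans fusion (H5 trans to CH3-10) is controlled by the (E)-geometry of C9=C10 (tether outside, CH3 inside) together with the tether-exo, sulfone-endo transition state; the absolute sense at C5 and C10 is controlled by C3, whose OTBS group should sit equatorial in the chair-like tether; the C6 centre (sulfonyl cis to H5) is lost in step 8. The step needs trans over cis fusion and one diene face, which the exo preference of the bulky C4 quaternary carbon and the equatorial OTBS group are expected to secure; the regiochemistry is fixed by the tether. The sulfone lowers the dienophile LUMO and the ethoxy group raises the diene HOMO, which should offset the hindered C5–C10 bond and the electronically less favoured orientation that the tether imposes.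

Step 8
Reactants: 11 trans-fused cycloadduct (enol ether sulfone)
Product: 14 cross-conjugated dienone, via Mannich base 12 (not isolated), via methiodide 13 (not isolated)
Conditions: CH2=NMe2+ I− (Eschenmoser's salt), CH2Cl2, 0 °C to rt; then MeI, rt; then DBU, CH2Cl2, rt
Reagents that add atoms: N,N-dimethylmethyleneiminium iodide, C=[N+](C)C.[I-]
Why: Mannich reaction of the regiodefined enol ether at C9 brings in C11, and E1cB loss of trimethylamine and of benzenesulfinate should give the 9(11),6-dien-8-one, in which C9 is sp2 so that its configuration can be set by protonation in step 9.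

Step 9
Reactants: 14 cross-conjugated dienone
Product: 16 butynyl enone, via titanium dienolate 15 (not isolated)
Conditions: allenyltributylstannane, TiCl4, CH2Cl2, −78 °C; then aqueous NaHCO3, −78 °C to rt
Reagents that add atoms: tributyl(propa-1,2-dienyl)stannane, C=C=C[Sn](CCCC)(CCCC)CCCC
Why: TiCl4-promoted conjugate propargylation (SE2′ attack of the allenylstannane on the exocyclic methylene C11) forms C11–C12, and kinetic protonation of the dienolate at C9 from the face opposite the axial CH3-10 should place the side chain equatorial (9S).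

Step 10
Reactants: 16 butynyl enone
Product: 18 alkenyl triflate, via lithium enolate 17 (not isolated)
Conditions: LiBH(s-Bu)3 (L-Selectride), THF, −78 °C; then PhNTf2, −78 °C to 0 °C
Reagents that add atoms: N-phenylbis(trifluoromethanesulfonimide), O=S(=O)(N(c1ccccc1)S(=O)(=O)C(F)(F)F)C(F)(F)F
Why: conjugate hydride addition to the C6=C7–C8=O enone should give the C7=C8 enolate regiospecifically without touching C9, and O-triflation fixes the alkene at C7=C8.

Step 11
Reactants: 18 alkenyl triflate
Product: 19 8-methyl-7-ene alkyne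
Conditions: MeMgBr (3 equiv), Fe(acac)3 (5 mol %), THF/NMP, −30 °C to 0 °C
Reagents that add atoms: methylmagnesium bromide, C[Mg]Br
Why: iron-catalysed cross-coupling of the alkenyl triflate with MeMgBr should install C17 with the alkene kept at C7=C8, and it avoids palladium, which could carbopalladate the alkyne; the terminal alkyne is only deprotonated and returns on work-up.

Step 12
Reactants: 19 8-methyl-7-ene alkyne
Product: 21 diterpenoid allylic alcohol, via alkenylalane 20 (not isolated)
Conditions: Me3Al (3 equiv), Cp2ZrCl2 (0.5 equiv), CH2Cl2, rt; then (CH2O)n, THF, 0 °C to rt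
Reagents that add atoms: trimethylaluminium, C[Al](C)C; formaldehyde (as paraformaldehyde), C=O
Why: Negishi syn-carboalumination (CH3 to C13, aluminium to C14) followed by hydroxymethylation of the alkenylalane with retention should give the (13E)-allylic alcohol with C12 trans to C15.

Step 13
Reactants: 22 16-bromohexadecan-1-ol
Product: 23 (16-bromohexadecyloxy)(tert-butyl)dimethylsilane
Conditions: TBSCl, imidazole, CH2Cl2, rt
Reagents that add atoms: tert-butyldimethylsilyl chloride, CC(C)(C)[Si](C)(C)Cl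
Why: standard silylation of the primary alcohol should allow Grignard formation at the other chain end.

Step 14
Reactants: 23 (16-bromohexadecyloxy)(tert-butyl)dimethylsilane; 24 16-bromohexadecanoic acid
Product: 27 32-(tert-butyldimethylsilyloxy)dotriacontanoic acid, via Grignard reagent 25 (not isolated), via magnesium carboxylate 26 (not isolated)
Conditions: 23, Mg, THF, 50 °C; 24, MeMgCl (1 equiv), THF, −20 °C; combine, Li2CuCl4 (3 mol %), −10 °C to rt; aqueous citric acid
Reagents that add atoms: none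
Why: Kochi-type copper-catalysed coupling of the primary alkyl Grignard reagent with the primary bromide of the carboxylate salt should join the two C16 chains to the C32 acid.

Step 15
Reactants: 21 diterpenoid allylic alcohol; 27 32-(tert-butyldimethylsilyloxy)dotriacontanoic acid
Product: 28 bis-TBS ester
Conditions: DCC, DMAP (cat.), CH2Cl2, rt
Reagents that add atoms: none
Why: Steglich esterification should acylate the only free hydroxyl group, the primary allylic C15–OH.

Step 16
Reactants: 28 bis-TBS ester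
Product: 29 target ester
Conditions: HF·pyridine, THF/pyridine, 0 °C to rt
Reagents that add atoms: none
Why: fluoride-mediated desilylation should remove both TBS ethers, while the allylic ester and both trisubstituted alkenes are expected to survive.

Compound list
1 | pent-4-yn-1-ol | C#CCCCO | starting material
2 | dimethyl{(1E)-5-[(dimethylalumanyl)oxy]-2-methylpent-1-en-1-yl}alumane | C[Al](C)OCCC/C(C)=C/[Al](C)C | intermediate
3 | (4E)-5-iodo-4-methylpent-4-en-1-ol | OCCC/C(C)=C/I | intermediate
4 | (4E)-5-iodo-4-methylpent-4-enal | O=CCC/C(C)=C/I | intermediate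
5 | (4R,7E)-8-iodo-3,3,7-trimethylocta-1,7-dien-4-yl bis[(1R,2S,3R,5R)-isopinocampheyl]borinate | C=CC(C)(C)[C@H](OB([C@H]1[C@H](C)[C@H]2C[C@@H](C1)C2(C)C)[C@H]1[C@H](C)[C@H]2C[C@@H](C1)C2(C)C)CC/C(C)=C/I | intermediate
6 | (4R,7E)-8-iodo-3,3,7-trimethylocta-1,7-dien-4-ol | C=CC(C)(C)[C@H](O)CC/C(C)=C/I | intermediate
7 | tert-butyl{[(4R,7E)-8-iodo-3,3,7-trimethylocta-1,7-dien-4-yl]oxy}dimethylsilane | C=CC(C)(C)[C@H](O[Si](C)(C)C(C)(C)C)CC/C(C)=C/I | intermediate
8 | tert-butyl{[(4R,7E)-2,8-diiodo-3,3,7-trimethyl-1-(phenylsulfonyl)oct-7-en-4-yl]oxy}dimethylsilane (both C2 epimers) | O=S(=O)(CC(I)C(C)(C)[C@H](O[Si](C)(C)C(C)(C)C)CC/C(C)=C/I)c1ccccc1 | intermediate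
9 | tert-butyl{[(1E,4R,7E)-8-iodo-3,3,7-trimethyl-1-(phenylsulfonyl)octa-1,7-dien-4-yl]oxy}dimethylsilane | O=S(=O)(/C=C/C(C)(C)[C@H](O[Si](C)(C)C(C)(C)C)CC/C(C)=C/I)c1ccccc1 | intermediate
10 | tert-butyl{[(1E,4R,7E)-9-ethoxy-3,3,7-trimethyl-1-(phenylsulfonyl)deca-1,7,9-trien-4-yl]oxy}dimethylsilane | O=S(=O)(/C=C/C(C)(C)[C@H](O[Si](C)(C)C(C)(C)C)CC/C(C)=C/C(=C)OCC)c1ccccc1 | intermediate
11 | trans-fused bicyclic cycloadduct (labdane locants: 3R-OTBS equatorial and cis to CH3-10; 5S with H5 trans to CH3-10; 10S; 6R-phenylsulfonyl cis to H5; 8-ethoxy enol ether C8=C9; 4,4,10-trimethyl) | CCOC1C[C@@H](S(=O)(=O)c3ccccc3)[C@@H]2C(C)(C)[C@H](O[Si](C)(C)C(C)(C)C)CC[C@@]2(C)C=1 | intermediate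
12 | Mannich base: 8-ketone of 11 bearing a 9-(dimethylaminomethyl) group trans to CH3-10, 6-phenylsulfonyl retained | O=C1C[C@@H](S(=O)(=O)c3ccccc3)[C@@H]2C(C)(C)[C@H](O[Si](C)(C)C(C)(C)C)CC[C@@]2(C)[C@H]1CN(C)C | intermediate
13 | trimethylammonium iodide of 12 | O=C1C[C@@H](S(=O)(=O)c3ccccc3)[C@@H]2C(C)(C)[C@H](O[Si](C)(C)C(C)(C)C)CC[C@@]2(C)[C@H]1C[N+](C)(C)C.[I-] | intermediate
14 | cross-conjugated dienone (labdane locants: 8-oxo, C6=C7, exocyclic C9=C11H2, 3-OTBS, 4,4,10-trimethyl; C3, C5 and C10 as in 11) | O=C1C=C[C@@H]2C(C)(C)[C@H](O[Si](C)(C)C(C)(C)C)CC[C@@]2(C)C1=C | intermediate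
15 | trichlorotitanium dienolate (8-O-titanium, C8=C9 and C6=C7, 9-but-3-ynyl) | Cl[Ti](Cl)(Cl)OC1C=C[C@@H]2C(C)(C)[C@H](O[Si](C)(C)C(C)(C)C)CC[C@@]2(C)C=1CCC#C | intermediate
16 | butynyl enone (8-oxo, C6=C7, 9-(but-3-ynyl) with H9 trans to CH3-10, 3-OTBS) | O=C1C=C[C@@H]2C(C)(C)[C@H](O[Si](C)(C)C(C)(C)C)CC[C@@]2(C)[C@@H]1CCC#C | intermediate
17 | lithium C7=C8 enolate of the 6,7-dihydro ketone | [Li]OC1=CC[C@@H]2C(C)(C)[C@H](O[Si](C)(C)C(C)(C)C)CC[C@@]2(C)[C@@H]1CCC#C | intermediate
18 | alkenyl triflate (8-trifluoromethanesulfonyloxy, C7=C8, 9-(but-3-ynyl), 3-OTBS) | O=S(=O)(OC1=CC[C@@H]2C(C)(C)[C@H](O[Si](C)(C)C(C)(C)C)CC[C@@]2(C)[C@@H]1CCC#C)C(F)(F)F | intermediate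
19 | 8-methyl-7-ene alkyne (C7=C8, CH3-17, 9-(but-3-ynyl), 3-OTBS; C3, C5, C9 and C10 as in 29) | CC1=CC[C@@H]2C(C)(C)[C@H](O[Si](C)(C)C(C)(C)C)CC[C@@]2(C)[C@@H]1CCC#C | intermediate
20 | (13E)-alkenyl(dimethyl)alane (aluminium on C14, CH3 on C13) | CC1=CC[C@@H]2C(C)(C)[C@H](O[Si](C)(C)C(C)(C)C)CC[C@@]2(C)[C@@H]1CC/C(C)=C/[Al](C)C | intermediate
21 | (3R,5S,9R,10S)-3-(tert-butyldimethylsilyloxy)labda-7,13E-dien-15-ol | CC1=CC[C@@H]2C(C)(C)[C@H](O[Si](C)(C)C(C)(C)C)CC[C@@]2(C)[C@@H]1CC/C(C)=C/CO | intermediate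
22 | 16-bromohexadecan-1-ol | OCCCCCCCCCCCCCCCCBr | starting material
23 | (16-bromohexadecyloxy)(tert-butyl)dimethylsilane | CC(C)(C)[Si](C)(C)OCCCCCCCCCCCCCCCCBr | intermediate
24 | 16-bromohexadecanoic acid | OC(=O)CCCCCCCCCCCCCCCBr | starting material
25 | [16-(tert-butyldimethylsilyloxy)hexadecyl]magnesium bromide | CC(C)(C)[Si](C)(C)OCCCCCCCCCCCCCCCC[Mg]Br | intermediate
26 | chloromagnesium 16-bromohexadecanoate | BrCCCCCCCCCCCCCCCC(=O)O[Mg]Cl | intermediate
27 | 32-(tert-butyldimethylsilyloxy)dotriacontanoic acid | CC(C)(C)[Si](C)(C)OCCCCCCCCCCCCCCCCCCCCCCCCCCCCCCCC(=O)O | intermediate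
28 | (3R,5S,9R,10S)-3-(tert-butyldimethylsilyloxy)labda-7,13E-dien-15-yl 32-(tert-butyldimethylsilyloxy)dotriacontanoate | CC1=CC[C@@H]2C(C)(C)[C@H](O[Si](C)(C)C(C)(C)C)CC[C@@]2(C)[C@@H]1CC/C(C)=C/COC(=O)CCCCCCCCCCCCCCCCCCCCCCCCCCCCCCCO[Si](C)(C)C(C)(C)C | intermediate
29 | (2E)-5-[(1R,4aS,6R,8aS)-6-hydroxy-2,5,5,8a-tetramethyl-1,4,4a,5,6,7,8,8a-octahydronaphthalen-1-yl]-3-methylpent-2-en-1-yl 32-hydroxydotriacontanoate | CC1=CC[C@@H]2C(C)(C)[C@H](O)CC[C@@]2(C)[C@@H]1CC/C(C)=C/COC(=O)CCCCCCCCCCCCCCCCCCCCCCCCCCCCCCCO | target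

Total step count: 16. Longest linear sequence: 14 steps (steps 1 to 12, then 15 and 16).

Steps most likely to fail

Step 7. The cycloaddition may be too slow, because the tether forces the electronically less favoured orientation and the C5–C10 bond joins two hindered carbons; it may also give poor trans/cis or facial selectivity. The fallback is a polar, stepwise ring construction that sets out from 7. Hydroboration–oxidation of the vinyl group (9-BBN; NaOH, H2O2) would give the primary alcohol F1. Stille coupling as in step 6 would give the ethoxydiene alcohol F2, and mild aqueous acid would hydrolyse it to the hydroxy enone F3. TEMPO/PhI(OAc)2 oxidation would give the keto aldehyde F4. Pyrrolidine/AcOH would then bring about an intramolecular enamine Michael addition (C5 to C10) followed by aldol condensation (C7 onto C6) under equilibrating conditions, giving the bicyclic enone F5. α′-Methylenation of F5 (paraformaldehyde, N-methylanilinium trifluoroacetate, THF, reflux) would return to 14.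

Step 9. The stannane may transfer an allenyl instead of a propargyl group, add to the carbonyl group, or the protonation at C9 may be unselective. The fallback sets out from 14. Mukaiyama–Michael addition of 1-(tert-butyldimethylsilyloxy)-1-methoxyethene (TiCl4, CH2Cl2, −78 °C) would give the keto ester F6, with C9 again set by protonation. Conjugate reduction as in step 10 would give the lithium enolate F7, trapped as the alkenyl triflate F8. Iron-catalysed methylation as in step 11 would give the ester F9, and i-Bu2AlH at −78 °C the aldehyde F10. Ohira–Bestmann homologation (dimethyl (1-diazo-2-oxopropyl)phosphonate, K2CO3, MeOH) would return to 19.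

Step 10. The bulky hydride may attack the carbonyl group instead of C6. The fallback sets out from 16: 1,2-addition of MeLi/CeCl3 (THF, −78 °C) would give the tertiary allylic alcohol F11, and ionic deoxygenation (Et3SiH, BF3·OEt2, CH2Cl2, −78 °C) through the allyl cation, with hydride delivery to C6, would return to 19.

Further compounds
F1 | step 7 | (4R,7E)-4-(tert-butyldimethylsilyloxy)-8-iodo-3,3,7-trimethyloct-7-en-1-ol | OCCC(C)(C)[C@H](O[Si](C)(C)C(C)(C)C)CC/C(C)=C/I
F2 | step 7 | (4R,7E)-4-(tert-butyldimethylsilyloxy)-9-ethoxy-3,3,7-trimethyldeca-7,9-dien-1-ol | OCCC(C)(C)[C@H](O[Si](C)(C)C(C)(C)C)CC/C(C)=C/C(=C)OCC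
F3 | step 7 | (3E,7R)-7-(tert-butyldimethylsilyloxy)-10-hydroxy-4,8,8-trimethyldec-3-en-2-one | OCCC(C)(C)[C@H](O[Si](C)(C)C(C)(C)C)CC/C(C)=C/C(C)=O
F4 | step 7 | (4R,7E)-4-(tert-butyldimethylsilyloxy)-3,3,7-trimethyl-9-oxodec-7-enal | O=CCC(C)(C)[C@H](O[Si](C)(C)C(C)(C)C)CC/C(C)=C/C(C)=O
F5 | step 7 | bicyclic enone (labdane locants: 8-oxo, C6=C7, C9H2, 3-OTBS, 4,4,10-trimethyl, trans-fused) | O=C1C=C[C@@H]2C(C)(C)[C@H](O[Si](C)(C)C(C)(C)C)CC[C@@]2(C)C1
F6 | step 9 | keto ester (8-oxo, C6=C7, 9-(2-methoxycarbonylethyl) with H9 trans to CH3-10, 3-OTBS) | O=C1C=C[C@@H]2C(C)(C)[C@H](O[Si](C)(C)C(C)(C)C)CC[C@@]2(C)[C@@H]1CCC(=O)OC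
F7 | step 9 | lithium C7=C8 enolate of the 6,7-dihydro derivative of F6 | [Li]OC1=CC[C@@H]2C(C)(C)[C@H](O[Si](C)(C)C(C)(C)C)CC[C@@]2(C)[C@@H]1CCC(=O)OC
F8 | step 9 | alkenyl triflate ester (8-trifluoromethanesulfonyloxy, C7=C8) | O=S(=O)(OC1=CC[C@@H]2C(C)(C)[C@H](O[Si](C)(C)C(C)(C)C)CC[C@@]2(C)[C@@H]1CCC(=O)OC)C(F)(F)F
F9 | step 9 | methyl ester with C7=C8 and CH3-17 | CC1=CC[C@@H]2C(C)(C)[C@H](O[Si](C)(C)C(C)(C)C)CC[C@@]2(C)[C@@H]1CCC(=O)OC
F10 | step 9 | C13 aldehyde with C7=C8 and CH3-17 | CC1=CC[C@@H]2C(C)(C)[C@H](O[Si](C)(C)C(C)(C)C)CC[C@@]2(C)[C@@H]1CCC=O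
F11 | step 10 | tertiary allylic alcohol (8-hydroxy-8-methyl, C6=C7, either C8 epimer) | CC1(O)C=C[C@@H]2C(C)(C)[C@H](O[Si](C)(C)C(C)(C)C)CC[C@@]2(C)[C@@H]1CCC#C
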